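## Analysis of the target

The target is a flavan-3-ol dimer; atoms of the upper unit are unprimed and those of the lower unit are primed. The upper unit (benzo ring A, pyran ring C, 4-hydroxyphenyl ring B) is a 5-deoxyflavan-3-ol with one hydroxyl at C7. The lower unit (benzo ring D, pyran ring F, catechol ring E) is epicatechin, and C4 of ring C is bonded to C8′ of ring D. There are five stereocentres, all R: C2, C3 and C4 (2,3-cis, 3,4-trans) and C2′, C3′ (cis). The sensitive features are six phenols including a catechol (air and base), the two benzylic ether bonds O1–C2 and O1′–C2′ (ionisation, base-induced epimerisation), and the doubly benzylic C4–C8′ bond. The difficulties are the 2,3-cis ("epi") arrangement in both heterocycles, the crowded C4 methine of fixed configuration, and attachment to ring D at C8′ rather than C6′. The strategy rests on one repeated motif: in rings C and F a phenolic oxygen (O1, O1′) is bound to a benzylic carbon (C2, C2′) that lies next to a carbinol (C3, C3′) with the same 2R,3R cis pattern, so that each ring is the footprint of a cis-aryl epoxide opened with inversion at its benzylic carbon by an ortho-hydroxyl, while the ring D oxygen sits between the two three-carbon chains.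

## Retrosynthetic reasoning

**24 ⇒ 23 ⇒ 22 (protecting groups).** Only protecting groups separate 24 from 22. The benzyl ethers on rings A and D are removed last by neutral hydrogenolysis of 23, so the free polyphenol never meets base. The pivalates on rings B and E are removed from 22 one step earlier. The ether/ester split is dictated by the key step: rings B and E must be electron-poor there, while rings A and D may stay electron-rich.

**22 ⇒ 19, through 20 and 21 (O1–C2 and O1′–C2′).** Cutting these two bonds gives a precursor in which both aryl groups and both C3 oxygens are already in place, and forming them creates C2 and C2′ stereospecifically. Any ring C–C disconnection would instead need a stereocontrolled nucleophilic addition next to an existing centre. Both rings and two stereocentres come from one reaction type. The forward reaction must be 6-endo and invertive at both benzylic carbons. The ring D oxygen can reach either oxirane, whereas the ring A oxygen can reach only the upper one. Therefore 19 keeps the ring D oxygen silylated while ring C closes (20); it is unmasked in the same flask (21) when only its own oxirane is left.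

**19 ⇒ 18 ⇒ 17 (oxirane C–O bonds).** Both oxiranes are traced to cis-alkenes. One chiral oxidant of a single handedness delivers both oxygens, because both units need the same sense; this sets C2, C3, C2′ and C3′. The reaction must select one face at each alkene and, at the upper one, override the adjacent C4 centre. The ring A oxygen travels as a TBS ether (removed 18 ⇒ 19) and the ring D oxygen as a more robust TIPS ether.

**17 ⇒ 16 (alkene geometry).** Both cis-alkenes come from alkynes by semihydrogenation. The alkynes are inert spectators in the earlier steps, and a propargylic carbon is what allows C4 to be built enantioselectively.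

**16 ⇒ 13 + 15; 13 ⇒ 12; 15 ⇒ 14 (ring B).** The sp–sp2 bond to ring B is cut (Sonogashira coupling with aryl iodide 15, made from 14). Before that the ring D hydroxyl of 12 is silylated to 13.

**12 ⇒ 7 + 11 (C4–C8′).** This is the central C–C disconnection: it divides the skeleton into halves and creates C4. The forward reaction is an enantioselective propargylic Friedel–Crafts alkylation. It must attack the carbon of 7 ortho to the hydroxyl, which fixes the 4→8 pattern. Acetate 11 comes from aldehyde 8 through 9 and 10.

**7 ⇒ 4 + 6; 6 ⇒ 5 (ring E).** The sp–sp2 bond to ring E is cut (Sonogashira coupling with aryl bromide 6, made from 5).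

**4 ⇒ 3 ⇒ 2 ⇒ 1 (lower chain).** The propargyl group on ring D is traced to a formyl group, because formylation of 1 is strictly ortho to the hydroxyl and so places the chain beside the future ring F oxygen. An ethynyl nucleophile gives 3, and removal of the benzylic oxygen gives 4.

## Alternatives that were turned down

**Alternative 1:** The disconnection is the aryl C8a–O1 bond of ring C, traced to a five-membered ketone. In the forward key step a buffered peracid converts indanone A2 into dihydrocoumarin A1 by Baeyer–Villiger migration of the ring A carbon to oxygen.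
- In favour: the oxygen can only end up on ring A, so the question of which phenol closes ring C never arises. The lower flavan enters complete, with C2′ and C3′ correct. All-benzyl protection needs one final hydrogenolysis. On these three points it is stronger than the chosen route.
- Against: the key step forms no stereocentre and no C–C bond. C4 must be set earlier by adding a very hindered tri-oxygenated aryl group to an indenone-type acceptor. After A1, ring B and the C3 hydroxyl are still missing, so aryl addition to the lactone, anomeric reduction and α-oxygenation must give 2,3-cis/3,4-trans under substrate control. The migrating carbon is meta to the benzyloxy group and gets no donor assistance over CH2 migration, and peracid can hydroxylate the phloroglucinol ring.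
- Comparison: the sequence after the key step is longer and stereochemically less secure. The chosen strategy sets C2/C3 and C2′/C3′ by catalyst control and transfers them stereospecifically with both aryl groups already attached.

**Alternative 2:** The disconnection is C3′–C4′ and O1′–C2′ of ring F. In the forward key step the ortho-quinone methide from hydroxymethyl phenol A4 is attacked by the enamine formed from aldehyde A5 and a chiral secondary amine, and the phenol closes on the aldehyde carbon to give lactol A3.
- In favour: two bonds, one of them C–C, and a ring form in one organocatalytic step. C3′ is set by the catalyst. The ring F position is fixed by the hydroxymethyl group, as securely as in the chosen route, and no cis-alkene is needed for the lower unit.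
- Against: A3 has no ring E. The aryl group must be introduced at anomeric C2′ cis to the 3′-benzyloxy group, whereas arylation of the derived oxocarbenium ion is expected anti to it, so a redox detour would follow. The methide must be generated on a substrate with a second free phenol and acid-labile benzylic ethers. The whole upper unit must first be made by other chemistry.
- Comparison: it is stronger in bond formation per step at the lower unit. It is weaker because the hardest centre of that unit, C2′, stays open, while the chosen strategy closes both heterocycles with every substituent in place.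

**Alternative 3:** The disconnection is the aryl–alkyl bond C4′–C4a′ of ring F. In the forward key step the terminal epoxide of aryl ether A7 is activated by the salt AuCl3 A8 together with the salt AgOTf A9, and the ring D carbon ortho to the ether oxygen attacks the CH2 terminus to give A6 with a free C3′ hydroxyl.
- In favour: C2′ and C3′ come from a chiral-pool three-carbon unit, which is more secure than a late epoxidation. The tether allows only the ortho carbon. A6 is one hydrogenolysis from the target, a shorter endgame than the chosen one.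
- Against: A7 needs an ether between a phenol crowded by the upper unit and an electron-rich secondary benzylic carbon of defined configuration, where substitution competes with ionisation. The same benzylic bond is exposed to A8 and A9 in the key step and can ionise. Only ring F is made; ring C and C4 need their own sequence.
- Comparison: it is stronger in the stereochemical security of the lower unit and in the endgame. The chosen strategy makes both heterocycles by one reaction type and forms the benzylic C–O bonds last, on electron-poor aryl groups.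

Key step: step 16

Remark on the chemistry: the facial sense of the copper–pybox catalyst in step 9 cannot be predicted with certainty for this substrate pair; the (S,S)-ligand is written, and its mirror image is used if it delivers the (S)-methine.
Remark on the chemistry: compound 8 is taken as a purchasable reagent.

## Steps

Step 1
Reactants: 1 3,5-bis(benzyloxy)phenol
Product: 2 2,4-bis(benzyloxy)-6-hydroxybenzaldehyde
Conditions: MgCl2, Et3N, (CH2O)n, MeCN, reflux
Reagents that add atoms: paraformaldehyde (formaldehyde), C=O
Why: Magnesium-phenoxide-directed ortho-formylation (Casnati–Skattebøl reaction) places the aldehyde only next to the hydroxyl; the two ortho positions of 1 are equivalent, so a single aldehyde is expected, and its carbon becomes C4′.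

Step 2
Reactants: 2 2,4-bis(benzyloxy)-6-hydroxybenzaldehyde
Product: 3 1-[2,4-bis(benzyloxy)-6-hydroxyphenyl]prop-2-yn-1-ol (racemic)
Conditions: HC≡CMgBr (3.5 equiv), THF, 0 °C → rt; aq. NH4Cl
Reagents that add atoms: ethynylmagnesium bromide, C#C[Mg]Br
Why: Grignard 1,2-addition to a salicylaldehyde; the first equivalent is consumed by the phenol and the excess adds to the chelated aldehyde. The carbinol centre is racemic and is removed in step 3.

Step 3
Reactants: 3 1-[2,4-bis(benzyloxy)-6-hydroxyphenyl]prop-2-yn-1-ol
Product: 4 3,5-bis(benzyloxy)-2-(prop-2-yn-1-yl)phenol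
Conditions: Et3SiH (5 equiv), TFA (3 equiv), CH2Cl2, −40 → 0 °C
Reagents that add atoms: none
Why: Ionic hydrogenation; the tri-oxygenated ring lets the benzylic propargylic alcohol ionise readily (protonated ortho-quinone methide) and the silane delivers hydride to the benzylic carbon.

Step 4
Reactants: 5 4-bromocatechol
Product: 6 4-bromo-1,2-phenylene bis(2,2-dimethylpropanoate)
Conditions: PivCl, Et3N, DMAP (cat.), CH2Cl2, 0 °C → rt
Reagents that add atoms: pivaloyl chloride, CC(C)(C)C(=O)Cl
Why: Standard O-acylation of both phenols; the esters protect the catechol and make ring E electron-poor for the key step.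

Step 5
Reactants: 4 3,5-bis(benzyloxy)-2-(prop-2-yn-1-yl)phenol; 6 4-bromo-1,2-phenylene bis(2,2-dimethylpropanoate)
Product: 7 4-{3-[2,4-bis(benzyloxy)-6-hydroxyphenyl]prop-1-yn-1-yl}-1,2-phenylene bis(2,2-dimethylpropanoate)
Conditions: Pd(PhCN)2Cl2 (3 mol %), P(t-Bu)3·HBF4 (6 mol %), CuI (2 mol %), i-Pr2NH, dioxane, rt
Reagents that add atoms: none
Why: Sonogashira coupling of a terminal alkyne with an aryl bromide; the bulky electron-rich phosphine allows room temperature, which limits propargyl–allene isomerisation and attack of the free phenol on the alkyne.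

Step 6
Reactants: 8 4-(benzyloxy)-2-hydroxybenzaldehyde
Product: 9 4-(benzyloxy)-2-[(tert-butyldimethylsilyl)oxy]benzaldehyde
Conditions: TBSCl, imidazole, DMF, rt
Reagents that add atoms: tert-butyldimethylsilyl chloride, CC(C)(C)[Si](C)(C)Cl
Why: Routine silylation of a phenol; the TBS ether masks the future O1 oxygen until just before the key step and can be removed in the presence of the TIPS ether.

Step 7
Reactants: 9 4-(benzyloxy)-2-[(tert-butyldimethylsilyl)oxy]benzaldehyde
Product: 10 1-{4-(benzyloxy)-2-[(tert-butyldimethylsilyl)oxy]phenyl}prop-2-yn-1-ol (racemic)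
Conditions: HC≡CMgBr (1.3 equiv), THF, −78 → −20 °C; aq. NH4Cl
Reagents that add atoms: ethynylmagnesium bromide, C#C[Mg]Br
Why: Grignard addition to an aryl aldehyde; a cold quench keeps the silyl group from migrating to the new alkoxide. The racemic centre is erased when the copper–allenylidene forms in step 9.

Step 8
Reactants: 10 1-{4-(benzyloxy)-2-[(tert-butyldimethylsilyl)oxy]phenyl}prop-2-yn-1-ol
Product: 11 1-{4-(benzyloxy)-2-[(tert-butyldimethylsilyl)oxy]phenyl}prop-2-yn-1-yl acetate (racemic)
Conditions: Ac2O, Et3N, DMAP (cat.), CH2Cl2, 0 °C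
Reagents that add atoms: acetic anhydride, CC(=O)OC(C)=O
Why: Esterification gives the leaving group for the propargylic substitution; the acetate is the least ionisable of the usual choices, which suits this electron-rich aryl group.

Step 9
Reactants: 7 4-{3-[2,4-bis(benzyloxy)-6-hydroxyphenyl]prop-1-yn-1-yl}-1,2-phenylene bis(2,2-dimethylpropanoate); 11 1-{4-(benzyloxy)-2-[(tert-butyldimethylsilyl)oxy]phenyl}prop-2-yn-1-yl acetate
Product: 12 (R)-propargyl phenol: 7 carrying at the ring carbon between OH and OBn the (1R)-1-{4-(benzyloxy)-2-[(tert-butyldimethylsilyl)oxy]phenyl}prop-2-yn-1-yl group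
Conditions: Cu(OTf)2 (5 mol %), (S,S)-Ph-pybox (6 mol %), i-Pr2NEt (1.2 equiv), MeOH/THF, −20 °C
Reagents that add atoms: none
Why: Copper-catalysed asymmetric propargylic Friedel–Crafts alkylation of an electron-rich phenol: the terminal alkyne forms a copper acetylide, loss of acetate gives a copper–allenylidene, and the free ortho carbon of 7 attacks its γ-carbon. Both enantiomers of 11 pass through the same planar intermediate, so the ligand alone sets C4 (R required). The other free ring carbon lies between the two benzyloxy groups; it is the more hindered site and, being para to the hydroxyl, cannot profit from hydrogen-bonded delivery by the phenol, which should direct attack ortho to OH and give the 4→8 connectivity.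

Step 10
Reactants: 12 (R)-propargyl phenol
Product: 13 triisopropylsilyl ether of 12 at the ring D hydroxyl
Conditions: TIPSOTf, 2,6-lutidine, CH2Cl2, 0 °C → rt
Reagents that add atoms: triisopropylsilyl triflate, CC(C)[Si](OS(=O)(=O)C(F)(F)F)(C(C)C)C(C)C
Why: Silyl triflate silylation of a hindered phenol; the mask stops the ring D oxygen from cyclising onto the neighbouring alkyne, from being oxidised in step 14 and from competing for the upper oxirane in step 16, and TIPS is chosen to survive removal of the TBS group.

Step 11
Reactants: 14 4-iodophenol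
Product: 15 4-iodophenyl 2,2-dimethylpropanoate
Conditions: PivCl, Et3N, DMAP (cat.), CH2Cl2, 0 °C → rt
Reagents that add atoms: pivaloyl chloride, CC(C)(C)C(=O)Cl
Why: Standard O-acylation; the ester protects the ring B phenol and lowers the donor strength of ring B for the key step.

Step 12
Reactants: 13 triisopropylsilyl ether of 12; 15 4-iodophenyl 2,2-dimethylpropanoate
Product: 16 diyne: 13 with the terminal alkyne carbon bonded to a 4-(pivaloyloxy)phenyl group; C4 (R)
Conditions: Pd(PPh3)2Cl2 (3 mol %), CuI (5 mol %), Et3N, THF, rt
Reagents that add atoms: none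
Why: Sonogashira coupling with an aryl iodide at room temperature; the weak amine base should leave the doubly benzylic propargylic C4–H untouched, so neither allene formation nor loss of configuration is expected.

Step 13
Reactants: 16 diyne
Product: 17 (Z,Z)-diene: both triple bonds of 16 reduced to cis double bonds; C4 (R)
Conditions: H2 (1 atm), Pd/CaCO3–Pb(OAc)2 (Lindlar catalyst), quinoline, EtOAc, rt
Reagents that add atoms: none
Why: Syn addition of hydrogen on the poisoned palladium surface gives both cis-alkenes (Lindlar semihydrogenation); benzyl ethers, aryl esters and silyl ethers are not touched under these conditions.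

Step 14
Reactants: 17 (Z,Z)-diene
Product: 18 bis(cis-epoxide): upper oxirane C2 (S), C3 (R); C4 (R); lower oxirane C2′ (S), C3′ (R); ring A OTBS, ring D OTIPS
Conditions: [(S,S)-salen]MnCl [(S,S)-N,N′-bis(3,5-di-tert-butylsalicylidene)-1,2-cyclohexanediaminomanganese chloride] (2 × 5 mol %), NaOCl (aq., pH 11.3), 4-phenylpyridine N-oxide, CH2Cl2, 0 °C
Reagents that add atoms: sodium hypochlorite, [Na+].[O-]Cl
Why: Jacobsen–Katsuki epoxidation of aryl-conjugated cis-alkenes; by analogy with cis-β-methylstyrene and indene, the (S,S)-complex should give the oxirane with benzylic S and adjacent R configuration at both sites, so one catalyst antipode serves both alkenes. The N-oxide additive favours collapse to the cis-epoxide.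

Step 15
Reactants: 18 bis(cis-epoxide)
Product: 19 ring A phenol: 18 without the TBS group, ring D OTIPS retained
Conditions: TBAF (1.05 equiv), AcOH (1.5 equiv), THF, −20 °C
Reagents that add atoms: none
Why: Fluoride cleaves the less hindered aryl TBS ether much faster than the di-ortho-substituted aryl TIPS ether; acetic acid keeps the freed oxygen protonated so that no base-type opening of the oxirane sets in.

Step 16
Reactants: 19 ring A phenol
Product: 22 protected dimer with rings C and F closed (benzyl ethers on rings A and D; pivalates on rings B and E; free C3 and C3′ hydroxyls), via ring C closed TIPS ether 20 (not isolated), via ring C closed phenol 21 (not isolated)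
Conditions: CSA (0.2 equiv), CH2Cl2, −20 → 0 °C; then TBAF (1.5 equiv), AcOH (1.5 equiv), THF, 0 °C → rt; then CSA (2 equiv), 0 °C → rt
Reagents that add atoms: none
Why: Acid activates the upper oxirane and the ring A hydroxyl attacks benzylic C2 from the side opposite the breaking C–O bond, forming O1–C2 and leaving the oxirane oxygen as the C3 hydroxyl (20); the closest known reaction type is the acid-catalysed cyclisation of 2-(3-aryloxiranylmethyl)phenols to flavan-3-ols. During this stage the ring D oxygen is a silyl ether, so the one hydroxyl that could reach both oxiranes cannot compete for the upper one; fluoride then frees it (21) and, with acid restored, it opens the only oxirane left at benzylic C2′, forming O1′–C2′. Ring C closes in a 6-endo epoxide-opening mode and ring F likewise; the 5-exo alternatives (attack at C3 or C3′) would give dihydrobenzofurans. C2 and C2′ are set by inversion at the S-configured benzylic oxirane carbons and become R, while C3 and C3′ keep their oxygen and configuration, so each ring is 2,3-cis; C4 is untouched and its R configuration places ring D trans to the C3 hydroxyl. The step needs endo rather than exo attack, inversion rather than ionisation, and the right oxygen at each oxirane: benzylic activation directs attack to C2 and C2′, the acyloxy groups on rings B and E hold back benzylic cation formation, and the silyl mask together with the position of the ring D oxygen between both chains fixes which oxygen closes which ring and hence the 4→8 pattern.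

Step 17
Reactants: 22 protected dimer
Product: 23 tri-O-benzyl dimer: 22 with the three pivalates removed
Conditions: K2CO3, MeOH/THF, 0 °C → rt, Ar; AcOH quench
Reagents that add atoms: none
Why: Base-catalysed transesterification of the three aryl pivalates; low temperature, argon and an acidic quench protect the freed catechol and avoid base-induced opening at C2 and C2′.

Step 18
Reactants: 23 tri-O-benzyl dimer
Product: 24 target, epiguibourtinidol-(4β→8)-epicatechin
Conditions: H2 (1 atm), Pd(OH)2/C, THF/MeOH, rt
Reagents that add atoms: none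
Why: Hydrogenolysis of the three aryl benzyl ethers under neutral conditions as the last step; the cyclic benzylic ethers O1–C2 and O1′–C2′ of flavan-3-ols are not expected to cleave under these conditions.

## Compound list

1 | 3,5-bis(benzyloxy)phenol | Oc1cc(OCc2ccccc2)cc(OCc2ccccc2)c1 | starting material
2 | 2,4-bis(benzyloxy)-6-hydroxybenzaldehyde | O=Cc1c(O)cc(OCc2ccccc2)cc1OCc1ccccc1 | intermediate
3 | 1-[2,4-bis(benzyloxy)-6-hydroxyphenyl]prop-2-yn-1-ol (racemic) | C#CC(O)c1c(O)cc(OCc2ccccc2)cc1OCc1ccccc1 | intermediate
4 | 3,5-bis(benzyloxy)-2-(prop-2-yn-1-yl)phenol | C#CCc1c(O)cc(OCc2ccccc2)cc1OCc1ccccc1 | intermediate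
5 | 4-bromocatechol (4-bromobenzene-1,2-diol) | Oc1ccc(Br)cc1O | starting material
6 | 4-bromo-1,2-phenylene bis(2,2-dimethylpropanoate) | CC(C)(C)C(=O)Oc1ccc(Br)cc1OC(=O)C(C)(C)C | intermediate
7 | 4-{3-[2,4-bis(benzyloxy)-6-hydroxyphenyl]prop-1-yn-1-yl}-1,2-phenylene bis(2,2-dimethylpropanoate) | CC(C)(C)C(=O)Oc1ccc(C#CCc2c(O)cc(OCc3ccccc3)cc2OCc2ccccc2)cc1OC(=O)C(C)(C)C | intermediate
8 | 4-(benzyloxy)-2-hydroxybenzaldehyde | O=Cc1ccc(OCc2ccccc2)cc1O | starting material
9 | 4-(benzyloxy)-2-[(tert-butyldimethylsilyl)oxy]benzaldehyde | O=Cc1ccc(OCc2ccccc2)cc1O[Si](C)(C)C(C)(C)C | intermediate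
10 | 1-{4-(benzyloxy)-2-[(tert-butyldimethylsilyl)oxy]phenyl}prop-2-yn-1-ol (racemic) | C#CC(O)c1ccc(OCc2ccccc2)cc1O[Si](C)(C)C(C)(C)C | intermediate
11 | 1-{4-(benzyloxy)-2-[(tert-butyldimethylsilyl)oxy]phenyl}prop-2-yn-1-yl acetate (racemic) | C#CC(OC(C)=O)c1ccc(OCc2ccccc2)cc1O[Si](C)(C)C(C)(C)C | intermediate
12 | 4-{3-[4,6-bis(benzyloxy)-3-[(1R)-1-{4-(benzyloxy)-2-[(tert-butyldimethylsilyl)oxy]phenyl}prop-2-yn-1-yl]-2-hydroxyphenyl]prop-1-yn-1-yl}-1,2-phenylene bis(2,2-dimethylpropanoate) | C#C[C@H](c1ccc(OCc2ccccc2)cc1O[Si](C)(C)C(C)(C)C)c1c(O)c(CC#Cc2ccc(OC(=O)C(C)(C)C)c(OC(=O)C(C)(C)C)c2)c(OCc2ccccc2)cc1OCc1ccccc1 | intermediate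
13 | triisopropylsilyl ether of 12 at the ring D hydroxyl; C4 (R) | C#C[C@H](c1ccc(OCc2ccccc2)cc1O[Si](C)(C)C(C)(C)C)c1c(O[Si](C(C)C)(C(C)C)C(C)C)c(CC#Cc2ccc(OC(=O)C(C)(C)C)c(OC(=O)C(C)(C)C)c2)c(OCc2ccccc2)cc1OCc1ccccc1 | intermediate
14 | 4-iodophenol | Oc1ccc(I)cc1 | starting material
15 | 4-iodophenyl 2,2-dimethylpropanoate | CC(C)(C)C(=O)Oc1ccc(I)cc1 | intermediate
16 | diyne: 13 with the terminal alkyne carbon bonded to 4-(pivaloyloxy)phenyl; C4 (R) | CC(C)(C)C(=O)Oc1ccc(C#C[C@H](c2ccc(OCc3ccccc3)cc2O[Si](C)(C)C(C)(C)C)c2c(O[Si](C(C)C)(C(C)C)C(C)C)c(CC#Cc3ccc(OC(=O)C(C)(C)C)c(OC(=O)C(C)(C)C)c3)c(OCc3ccccc3)cc2OCc2ccccc2)cc1 | intermediate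
17 | (Z,Z)-diene: both alkynes of 16 as cis-alkenes; C4 (R) | CC(C)(C)C(=O)Oc1ccc(/C=C\[C@H](c2ccc(OCc3ccccc3)cc2O[Si](C)(C)C(C)(C)C)c2c(O[Si](C(C)C)(C(C)C)C(C)C)c(C/C=C\c3ccc(OC(=O)C(C)(C)C)c(OC(=O)C(C)(C)C)c3)c(OCc3ccccc3)cc2OCc2ccccc2)cc1 | intermediate
18 | bis(cis-epoxide): upper oxirane C2 (S), C3 (R); C4 (R); lower oxirane C2′ (S), C3′ (R); ring A OTBS; ring D OTIPS | CC(C)(C)C(=O)Oc1ccc([C@@H]2O[C@@H]2[C@@H](c3c(OCc5ccccc5)cc(OCc5ccccc5)c(C[C@H]4O[C@H]4c6ccc(OC(=O)C(C)(C)C)c(OC(=O)C(C)(C)C)c6)c3O[Si](C(C)C)(C(C)C)C(C)C)c2ccc(OCc5ccccc5)cc2O[Si](C)(C)C(C)(C)C)cc1 | intermediate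
19 | ring A phenol: 18 without TBS, ring D OTIPS retained (precursor of the key step) | CC(C)(C)C(=O)Oc1ccc([C@@H]2O[C@@H]2[C@@H](c3c(OCc5ccccc5)cc(OCc5ccccc5)c(C[C@H]4O[C@H]4c6ccc(OC(=O)C(C)(C)C)c(OC(=O)C(C)(C)C)c6)c3O[Si](C(C)C)(C(C)C)C(C)C)c2ccc(OCc5ccccc5)cc2O)cc1 | intermediate
20 | ring C closed TIPS ether: (2R,3R,4R)-chroman with free C3 hydroxyl, ring D OTIPS, lower (2′S,3′R)-oxirane intact | CC(C)(C)C(=O)Oc1ccc([C@H]2Oc3cc(OCc5ccccc5)ccc3[C@H](c3c(OCc5ccccc5)cc(OCc5ccccc5)c(C[C@H]4O[C@H]4c6ccc(OC(=O)C(C)(C)C)c(OC(=O)C(C)(C)C)c6)c3O[Si](C(C)C)(C(C)C)C(C)C)[C@H]2O)cc1 | intermediate (not isolated)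
21 | ring C closed phenol: 20 without the TIPS group | CC(C)(C)C(=O)Oc1ccc([C@H]2Oc3cc(OCc5ccccc5)ccc3[C@H](c3c(OCc5ccccc5)cc(OCc5ccccc5)c(C[C@H]4O[C@H]4c6ccc(OC(=O)C(C)(C)C)c(OC(=O)C(C)(C)C)c6)c3O)[C@H]2O)cc1 | intermediate (not isolated)
22 | 4-[(2R,3R)-5,7-bis(benzyloxy)-8-{(2R,3R,4R)-7-(benzyloxy)-3-hydroxy-2-[4-(pivaloyloxy)phenyl]chroman-4-yl}-3-hydroxychroman-2-yl]-1,2-phenylene bis(2,2-dimethylpropanoate) | CC(C)(C)C(=O)Oc1ccc([C@H]2Oc3cc(OCc5ccccc5)ccc3[C@H](c3c(OCc5ccccc5)cc(OCc5ccccc5)c4c3O[C@H](c3ccc(OC(=O)C(C)(C)C)c(OC(=O)C(C)(C)C)c3)[C@H](O)C4)[C@H]2O)cc1 | intermediate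
23 | (2R,3R)-5,7-bis(benzyloxy)-8-[(2R,3R,4R)-7-(benzyloxy)-3-hydroxy-2-(4-hydroxyphenyl)chroman-4-yl]-2-(3,4-dihydroxyphenyl)chroman-3-ol | Oc1ccc([C@H]2Oc3cc(OCc5ccccc5)ccc3[C@H](c3c(OCc5ccccc5)cc(OCc5ccccc5)c4c3O[C@H](c3ccc(O)c(O)c3)[C@H](O)C4)[C@H]2O)cc1 | intermediate
24 | (2R,3R)-2-(3,4-dihydroxyphenyl)-8-[(2R,3R,4R)-3,7-dihydroxy-2-(4-hydroxyphenyl)chroman-4-yl]chroman-3,5,7-triol | Oc1ccc([C@H]2Oc3cc(O)ccc3[C@H](c3c(O)cc(O)c4c3O[C@H](c3ccc(O)c(O)c3)[C@H](O)C4)[C@H]2O)cc1 | target

## Step count and least certain steps

Total: 18 steps. Longest linear sequence: 13 steps (1 → 2 → 3 → 4 → 7 → 12 → 13 → 16 → 17 → 18 → 19 → 22 → 23 → 24, i.e. steps 1, 2, 3, 5, 9, 10, 12, 13, 14, 15, 16, 17, 18).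

**Step 16 (key step).** The most likely failure is loss of the waiting lower oxirane. It has to survive the first acid stage and the fluoride stage, where it can be opened by acetate or fluoride or rearrange to a ketone. The crowded upper benzylic carbon may also ionise in part, which erodes inversion. The fallback gives up the single flask and makes the two oxiranes one after the other, so that the lower one does not exist while ring C is closed. It sets out from 13 and returns at 20. Rhodium-catalysed trans-hydroboration of the terminal alkyne of 13 ([Rh(cod)Cl]2, P(i-Pr)3, Et3N, pinacolborane) should give the (Z)-alkenyl pinacol boronate F1, and Suzuki–Miyaura coupling with 15 (Pd(dppf)Cl2, K3PO4, THF/H2O) then gives the upper cis-styrene F2, in which the lower alkyne is intact. [(S,S)-salen]MnCl with NaOCl epoxidises only the alkene and gives the upper mono-epoxide F3, buffered TBAF frees the ring A phenol F4, and CSA closes ring C to the alkynyl chroman F5. Semihydrogenation over Pd/CaCO3–Pb(OAc)2 gives the lower cis-alkene F6, and a second epoxidation with the same manganese complex gives 20, which is desilylated and closed to 22 as in the second half of step 16.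

**Step 9.** The most likely failure is low enantioselectivity or attack through the wrong atom. The 2,4-dioxygenated aryl group lets acetate 11 ionise without copper (racemic background), and the hindered phenol 7 may react through oxygen or through the carbon para to the hydroxyl. The fallback sets out from 10 and 7. A Brønsted acid (TsOH·H2O cat., CH2Cl2, 0 °C) forms the propargylic cation from alcohol 10, and a Friedel–Crafts reaction, in which any aryl propargyl ether re-ionises and funnels to carbon, gives the racemic propargyl phenol F7. Preparative chromatography on a chiral stationary phase then gives the R enantiomer, which is 12.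

**Step 14.** The most likely failure is leakage from cis- to trans-epoxide through the stepwise radical pathway. Poor facial control at the hindered upper alkene, where the catalyst must override C4, and chlorination of the free ring D position are further risks. The fallback changes the oxidant class. A chiral dioxirane made in situ from an oxazolidinone-bearing sugar ketone of the Shi type and KHSO5 (Oxone), with K2CO3 in buffered DME/water at 0 °C, transfers oxygen in a concerted way, so the cis geometry cannot be lost. It sets out from 17 and returns at 18; no new compound is made.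

**Step 3.** The most likely failure is capture of the cation by a second electron-rich ring (oligomerisation) or hydride delivery at the alkyne terminus (allene formation). The fallback avoids the cation and sets out from 2. Boc2O with i-Pr2NEt and DMAP gives the aryl tert-butyl carbonate F8, and BH3·SMe2 reduces the aldehyde to the benzylic alcohol F9. HC≡CMgBr (2.5 equiv, THF, −78 °C → rt) then deprotonates the alcohol, the carbonate migrates and is expelled to give the ortho-quinone methide, and the acetylide adds to its methylene carbon. The product is 4.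

**Step 15.** The most likely failure is incomplete discrimination between the two silyl ethers, or early opening of an oxirane by a phenoxide if buffering is insufficient. The fallback sets out from 18. Excess buffered TBAF removes both silyl groups to give the diphenol bis-epoxide F10, and CSA closes both rings concurrently to 22. Regiocontrol at the upper oxirane then rests only on the faster closure of ring F, and any mis-closed isomer must be separated.

## Further compounds

F1 | step 16 | (Z)-alkenyl pinacol boronate: 13 with the terminal alkyne converted to cis-CH=CH–B(pin); C4 (R) | CC1(C)OB(/C=C\[C@H](c2ccc(OCc3ccccc3)cc2O[Si](C)(C)C(C)(C)C)c2c(O[Si](C(C)C)(C(C)C)C(C)C)c(CC#Cc3ccc(OC(=O)C(C)(C)C)c(OC(=O)C(C)(C)C)c3)c(OCc3ccccc3)cc2OCc2ccccc2)OC1(C)C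
F2 | step 16 | upper cis-styrene with the lower alkyne intact; C4 (R) | CC(C)(C)C(=O)Oc1ccc(/C=C\[C@H](c2ccc(OCc3ccccc3)cc2O[Si](C)(C)C(C)(C)C)c2c(O[Si](C(C)C)(C(C)C)C(C)C)c(CC#Cc3ccc(OC(=O)C(C)(C)C)c(OC(=O)C(C)(C)C)c3)c(OCc3ccccc3)cc2OCc2ccccc2)cc1
F3 | step 16 | upper mono-epoxide C2 (S), C3 (R), C4 (R) with the lower alkyne, ring A OTBS, ring D OTIPS | CC(C)(C)C(=O)Oc1ccc([C@@H]2O[C@@H]2[C@@H](c3c(OCc5ccccc5)cc(OCc5ccccc5)c(CC#Cc6ccc(OC(=O)C(C)(C)C)c(OC(=O)C(C)(C)C)c6)c3O[Si](C(C)C)(C(C)C)C(C)C)c2ccc(OCc5ccccc5)cc2O[Si](C)(C)C(C)(C)C)cc1
F4 | step 16 | ring A phenol of F3 | CC(C)(C)C(=O)Oc1ccc([C@@H]2O[C@@H]2[C@@H](c3c(OCc5ccccc5)cc(OCc5ccccc5)c(CC#Cc6ccc(OC(=O)C(C)(C)C)c(OC(=O)C(C)(C)C)c6)c3O[Si](C(C)C)(C(C)C)C(C)C)c2ccc(OCc5ccccc5)cc2O)cc1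
F5 | step 16 | (2R,3R,4R)-chroman with the lower alkyne and ring D OTIPS | CC(C)(C)C(=O)Oc1ccc([C@H]2Oc3cc(OCc5ccccc5)ccc3[C@H](c3c(OCc5ccccc5)cc(OCc5ccccc5)c(CC#Cc6ccc(OC(=O)C(C)(C)C)c(OC(=O)C(C)(C)C)c6)c3O[Si](C(C)C)(C(C)C)C(C)C)[C@H]2O)cc1
F6 | step 16 | (2R,3R,4R)-chroman with the lower cis-alkene and ring D OTIPS | CC(C)(C)C(=O)Oc1ccc([C@H]2Oc3cc(OCc5ccccc5)ccc3[C@H](c3c(OCc5ccccc5)cc(OCc5ccccc5)c(C/C=C\c6ccc(OC(=O)C(C)(C)C)c(OC(=O)C(C)(C)C)c6)c3O[Si](C(C)C)(C(C)C)C(C)C)[C@H]2O)cc1
F7 | step 9 | racemic propargyl phenol (racemate of 12) | C#CC(c1ccc(OCc2ccccc2)cc1O[Si](C)(C)C(C)(C)C)c1c(O)c(CC#Cc2ccc(OC(=O)C(C)(C)C)c(OC(=O)C(C)(C)C)c2)c(OCc2ccccc2)cc1OCc1ccccc1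
F0 | step 14 | none | none
F8 | step 3 | tert-butyl 3,5-bis(benzyloxy)-2-formylphenyl carbonate | CC(C)(C)OC(=O)Oc1cc(OCc2ccccc2)cc(OCc2ccccc2)c1C=O
F9 | step 3 | tert-butyl 3,5-bis(benzyloxy)-2-(hydroxymethyl)phenyl carbonate | CC(C)(C)OC(=O)Oc1cc(OCc2ccccc2)cc(OCc2ccccc2)c1CO
F10 | step 15 | diphenol bis(cis-epoxide): 18 without both silyl groups | CC(C)(C)C(=O)Oc1ccc([C@@H]2O[C@@H]2[C@@H](c3c(OCc5ccccc5)cc(OCc5ccccc5)c(C[C@H]4O[C@H]4c6ccc(OC(=O)C(C)(C)C)c(OC(=O)C(C)(C)C)c6)c3O)c2ccc(OCc5ccccc5)cc2O)cc1
A1 | alternative 1 | 7-benzyloxy-4-(penta-O-benzylepicatechin-8-yl)chroman-2-one | O=C1C[C@@H](c3c(OCc5ccccc5)cc(OCc5ccccc5)c4c3O[C@H](c3ccc(OCc5ccccc5)c(OCc5ccccc5)c3)[C@H](OCc5ccccc5)C4)c2ccc(OCc5ccccc5)cc2O1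
A2 | alternative 1 | 6-benzyloxy-3-(penta-O-benzylepicatechin-8-yl)indan-1-one | O=C1C[C@@H](c3c(OCc5ccccc5)cc(OCc5ccccc5)c4c3O[C@H](c3ccc(OCc5ccccc5)c(OCc5ccccc5)c3)[C@H](OCc5ccccc5)C4)c2ccc(OCc5ccccc5)cc12
A3 | alternative 2 | ring F lactol with 3′-benzyloxy group (anomeric mixture) | c5ccccc5COc1ccc([C@H]2Oc3cc(OCc5ccccc5)ccc3[C@H](c3c(O)cc(OCc5ccccc5)c4c3OC(O)[C@H](OCc5ccccc5)C4)[C@H]2OCc5ccccc5)cc1
A4 | alternative 2 | ring D hydroxymethyl phenol carrying the benzylated upper unit | c5ccccc5COc1ccc([C@H]2Oc3cc(OCc5ccccc5)ccc3[C@H](c3c(O)cc(OCc5ccccc5)c(CO)c3O)[C@H]2OCc5ccccc5)cc1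
A5 | alternative 2 | benzyloxyacetaldehyde | O=CCOCc1ccccc1
A6 | alternative 3 | hepta-O-benzyl target with free C3′ hydroxyl | c5ccccc5COc1ccc([C@H]2Oc3cc(OCc5ccccc5)ccc3[C@H](c3c(OCc5ccccc5)cc(OCc5ccccc5)c4c3O[C@H](c3ccc(OCc5ccccc5)c(OCc5ccccc5)c3)[C@H](O)C4)[C@H]2OCc5ccccc5)cc1
A7 | alternative 3 | ring D aryl ether of the 1-aryl-2,3-epoxypropan-1-ol unit | c5ccccc5COc1ccc([C@H]2Oc3cc(OCc5ccccc5)ccc3[C@H](c3c(OCc5ccccc5)cc(OCc5ccccc5)cc3O[C@H](c3ccc(OCc5ccccc5)c(OCc5ccccc5)c3)[C@H]3CO3)[C@H]2OCc5ccccc5)cc1
A8 | alternative 3 | gold trichloride | Cl[Au](Cl)Cl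
A9 | alternative 3 | silver triflate | [Ag+].[O-]S(=O)(=O)C(F)(F)F
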